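**Retrosynthetic overview**

1. The target (benzo ring A, aryl ring B, pyranone ring C, dimethylpyran ring D) is a constitutional isomer of a flavanone bis-ether carrying both C5 units on oxygen: O7–CMe2–CH=CH2 on ring A and O4'–CMe2–C≡CH on ring B. One thermal operation converts this ether into the target and closes ring D last, joining O4' to CMe2 in an oxa-6π electrocyclisation of an o-quinone methide.
2. Enabling features: O4' lies para to C1', so C3' and C5' of ring B are equivalent and only one chromene can arise. The vinylogous ester O1–C8a=C4a–C4=O fixes a C7=C8 double bond in ring A, which sends the allyl shift to C8 and not C6. Both O-bound carbons are tertiary, which brings both barriers into one temperature window.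
3. C2 is set before the key step. The racemic bis-ether flavanone is funnelled by dynamic kinetic transfer hydrogenation into the cis-(2S,4S)-flavan-4-ol, and the temporary C4 carbinol is then oxidised back to the ketone.
4. Ring C comes from oxa-Michael closure of a chalcone made by Claisen–Schmidt union of an acetophenone and a benzaldehyde. Both ethers derive from one C5 chloride and are differentiated by a semihydrogenation before the union.
5. Ring order: A and B are purchased, C is closed in step 5, D in step 8. No protecting group is used, because the C5 units mask both phenols until the last step.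

Key step: step 8

Assumption: the stereodescriptor of the target is read as (2S). The facial sense of the (S,S)-catalyst in step 6 is taken from the usual model for aryl ketones, and the mirror-image catalyst would be used if the sense proved opposite.

**Step 1**
Reactants: 1 2,4-dihydroxyacetophenone; 2 3-chloro-3-methylbut-1-yne
Product: 3 1-[2-hydroxy-4-(2-methylbut-3-yn-2-yloxy)phenyl]ethan-1-one
Conditions: K2CO3, KI (cat.), CuI (cat.), acetone, 56 °C
Reagents that add atoms: none
Why: Copper-assisted Williamson-type O-propargylation, in which the 2-OH is tied up by its hydrogen bond to the acetyl C=O, so only the free and more acidic 4-OH should be alkylated at the tertiary carbon of the chloride.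

**Step 2**
Reactants: 3 1-[2-hydroxy-4-(2-methylbut-3-yn-2-yloxy)phenyl]ethan-1-one
Product: 4 1-[2-hydroxy-4-(2-methylbut-3-en-2-yloxy)phenyl]ethan-1-one
Conditions: H2 (1 atm, one equivalent taken up), Pd/CaCO3 poisoned with Pb(OAc)2 (Lindlar catalyst), quinoline, EtOAc, rt
Reagents that add atoms: none
Why: Lindlar semihydrogenation should stop at the terminal alkene and leave the aryl ketone and the tertiary C–O bond untouched, at a temperature far below that of any sigmatropic shift.

**Step 3**
Reactants: 5 4-hydroxybenzaldehyde; 2 3-chloro-3-methylbut-1-yne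
Product: 6 4-(2-methylbut-3-yn-2-yloxy)benzaldehyde
Conditions: K2CO3, KI (cat.), CuI (cat.), DMF, 60 °C
Reagents that add atoms: none
Why: This is the same copper-assisted O-propargylation on an acidic para-formylphenol, and the ether should be stable at this temperature because its rearrangement needs much stronger heating.

**Step 4**
Reactants: 4 1-[2-hydroxy-4-(2-methylbut-3-en-2-yloxy)phenyl]ethan-1-one; 6 4-(2-methylbut-3-yn-2-yloxy)benzaldehyde
Product: 7 (E)-1-[2-hydroxy-4-(2-methylbut-3-en-2-yloxy)phenyl]-3-[4-(2-methylbut-3-yn-2-yloxy)phenyl]prop-2-en-1-one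
Conditions: KOH (3 equiv), EtOH–H2O, 0 °C to rt; then 1 M HCl to pH 7 at 0 °C
Reagents that add atoms: none
Why: Claisen–Schmidt condensation with E1cB dehydration should give the (E)-enone under thermodynamic control, and both tertiary ethers and the alkyne (which has no propargylic hydrogen to isomerise) are inert to cold alcoholic KOH.

**Step 5**
Reactants: 7 the (E)-chalcone bis-ether
Product: 8 rac-7-(2-methylbut-3-en-2-yloxy)-2-[4-(2-methylbut-3-yn-2-yloxy)phenyl]chroman-4-one
Conditions: NaOAc, EtOH, 70 °C; unreacted 7 separated and resubmitted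
Reagents that add atoms: none
Why: Chalcone–flavanone isomerisation by 6-endo-trig intramolecular oxa-Michael addition of the only free phenol (2'-OH) should close ring C as the racemate under a base too mild to harm the ethers.

**Step 6**
Reactants: 8 the racemic bis-ether flavanone
Product: 9 (2S,4S)-7-(2-methylbut-3-en-2-yloxy)-2-[4-(2-methylbut-3-yn-2-yloxy)phenyl]chroman-4-ol (2,4-cis), via chalcone 7 (not isolated)
Conditions: RuCl[(S,S)-TsDPEN](p-cymene) (2 mol %), HCO2H/DBU (1:1.2), MeCN, 35 °C
Reagents that add atoms: none
Why: Noyori-type asymmetric transfer hydrogenation run as a dynamic kinetic resolution, in which free DBU racemises 8 through reversible retro-oxa-Michael opening to 7 while the (S,S)-catalyst reduces only the matched (2S)-ketone to the (4S)-alcohol with 2-aryl and 4-OH cis, so C2 is fixed as S by catalyst control.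

**Step 7**
Reactants: 9 the (2S,4S)-flavan-4-ol bis-ether
Product: 10 (2S)-7-(2-methylbut-3-en-2-yloxy)-2-[4-(2-methylbut-3-yn-2-yloxy)phenyl]chroman-4-one
Conditions: Dess–Martin periodinane, pyridine, CH2Cl2, 0 °C to rt
Reagents that add atoms: none
Why: Pyridine-buffered Dess–Martin oxidation should remove the temporary C4 stereocentre without acid that would ionise the benzylic carbinol or the tertiary ethers, and without base able to open ring C, so C2 stays S.

**Step 8**
Reactants: 10 the (2S)-flavanone bis-ether
Product: 14 (2S)-2-(2,2-dimethyl-2H-chromen-6-yl)-7-hydroxy-8-(3-methylbut-2-en-1-yl)chroman-4-one, via prenylphenol 11 (not isolated), via allenylphenol 12 (not isolated), via quinone methide 13 (not isolated)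
Conditions: o-xylene (0.02 M, degassed), 140 °C, Ar, silanised sealed tube
Reagents that add atoms: none
Why: Heating first drives the aromatic Claisen [3,3] shift of the O7 1,1-dimethylallyl ether to C8 with allyl inversion and rearomatisation (11), then the propargyl Claisen [3,3] shift of the O4' ether to C3', enolisation to allenylphenol 12, a [1,5]-H shift from O4'–H to the central allene carbon to give the (Z)-o-quinone methide 13, and a thermally allowed disrotatory oxa-6π electrocyclisation that joins O4' to CMe2. The closest known reaction types are the thermal rearrangement of aryl 1,1-dimethylallyl ethers to o-prenylphenols and of aryl 1,1-dimethylpropargyl ethers to 2,2-dimethyl-2H-chromenes, here run side by side in one flask as a pure isomerisation. The one ring closed is the six-membered pyran ring D, by 6π electrocyclic closure of the 1-oxatriene O4'=C4'–C3'=CH–CH=CMe2, made irreversible by the rearomatisation of ring B. No stereocentre is created, and C2 is a spectator that should hold because the medium is neutral, aprotic and non-polar, so the enolate needed for retro-oxa-Michael opening of ring C is not available. Site selectivity in ring A (C8 over C6) rests on the C7=C8 bond fixation imposed by the vinylogous ester O1–C8a=C4a–C4=O, and in ring B none is needed because C3' and C5' are equivalent. Chemoselectivity between the two ethers is built in, since the alkene-level unit can only end as the open prenyl chain beside a free 7-OH and the alkyne-level unit can only end as the chromene, while high dilution and acid-free glass suppress intermolecular capture of 13 and elimination from the tertiary ethers.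

**Compound list**

1 | 2,4-dihydroxyacetophenone | CC(=O)c1ccc(O)cc1O | starting material
2 | 3-chloro-3-methylbut-1-yne | CC(C)(Cl)C#C | starting material
3 | 1-[2-hydroxy-4-(2-methylbut-3-yn-2-yloxy)phenyl]ethan-1-one | CC(=O)c1ccc(OC(C)(C)C#C)cc1O | intermediate
4 | 1-[2-hydroxy-4-(2-methylbut-3-en-2-yloxy)phenyl]ethan-1-one | CC(=O)c1ccc(OC(C)(C)C=C)cc1O | intermediate
5 | 4-hydroxybenzaldehyde | O=Cc1ccc(O)cc1 | starting material
6 | 4-(2-methylbut-3-yn-2-yloxy)benzaldehyde | O=Cc1ccc(OC(C)(C)C#C)cc1 | intermediate
7 | (E)-1-[2-hydroxy-4-(2-methylbut-3-en-2-yloxy)phenyl]-3-[4-(2-methylbut-3-yn-2-yloxy)phenyl]prop-2-en-1-one | C=CC(C)(C)Oc1ccc(C(=O)/C=C/c2ccc(OC(C)(C)C#C)cc2)c(O)c1 | intermediate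
8 | rac-7-(2-methylbut-3-en-2-yloxy)-2-[4-(2-methylbut-3-yn-2-yloxy)phenyl]chroman-4-one | C=CC(C)(C)Oc1ccc2c(c1)OC(c1ccc(OC(C)(C)C#C)cc1)CC2=O | intermediate
9 | (2S,4S)-7-(2-methylbut-3-en-2-yloxy)-2-[4-(2-methylbut-3-yn-2-yloxy)phenyl]chroman-4-ol | C=CC(C)(C)Oc1ccc2c(c1)O[C@H](c1ccc(OC(C)(C)C#C)cc1)C[C@@H]2O | intermediate
10 | (2S)-7-(2-methylbut-3-en-2-yloxy)-2-[4-(2-methylbut-3-yn-2-yloxy)phenyl]chroman-4-one | C=CC(C)(C)Oc1ccc2c(c1)O[C@H](c1ccc(OC(C)(C)C#C)cc1)CC2=O | intermediate
11 | (2S)-7-hydroxy-8-(3-methylbut-2-en-1-yl)-2-[4-(2-methylbut-3-yn-2-yloxy)phenyl]chroman-4-one | CC(C)=CCc1c(O)ccc2c1O[C@H](c1ccc(OC(C)(C)C#C)cc1)CC2=O | intermediate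
12 | (2S)-7-hydroxy-2-[4-hydroxy-3-(3-methylbuta-1,2-dien-1-yl)phenyl]-8-(3-methylbut-2-en-1-yl)chroman-4-one | CC(C)=CCc1c(O)ccc2c1O[C@H](c1ccc(O)c(C=C=C(C)C)c1)CC2=O | intermediate
13 | (2S)-7-hydroxy-8-(3-methylbut-2-en-1-yl)-2-[(3Z)-3-(3-methylbut-2-en-1-ylidene)-4-oxocyclohexa-1,5-dien-1-yl]chroman-4-one | CC(C)=CCc1c(O)ccc2c1O[C@H](C1=C/C(=C/C=C(C)C)C(=O)C=C1)CC2=O | intermediate
14 | (2S)-2-(2,2-dimethyl-2H-chromen-6-yl)-7-hydroxy-8-(3-methylbut-2-en-1-yl)chroman-4-one | CC(C)=CCc1c(O)ccc2c1O[C@H](c1ccc3c(c1)C=CC(C)(C)O3)CC2=O | target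

**Step count**

Total step count: 8. Longest linear sequence: 7 (steps 1, 2, 4, 5, 6, 7, 8).

**Steps most likely to fail**

- **Step 8.** Prolonged heating may erode the configuration at C2 through slow thermal opening and reclosure of ring C. Part of the allyl shift may leak to C6, and a C5 unit may be lost by elimination from a tertiary ether.
 - Fallback: the pericyclic cascade is moved to the achiral stage and the stereocentre is introduced afterwards.
 - It sets out from 7, which is heated in o-xylene at 140 °C to give (E)-1-[2,4-dihydroxy-3-(3-methylbut-2-en-1-yl)phenyl]-3-(2,2-dimethyl-2H-chromen-6-yl)prop-2-en-1-one F1. Here the chelated 2'-OH reinforces the bond fixation.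
 - NaOAc in EtOH then closes ring C to the racemic flavanone F2.
 - A transfer-hydrogenation kinetic resolution follows (RuCl[(R,R)-TsDPEN](p-cymene), HCO2H/Et3N 5:2, EtOAc, rt, stopped near half conversion). It should reduce only the (2R)-enantiomer to the cis-(2R,4R)-chromane-4,7-diol F3 and leave the (2S)-ketone, which is 14.

- **Step 6.** Racemisation of the mismatched enantiomer may be slower than its background reduction, or the transient enone may itself be reduced.
 - Fallback: a plain kinetic resolution replaces the dynamic process.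
 - It sets out from 8, which is treated with RuCl[(R,R)-TsDPEN](p-cymene) in HCO2H/Et3N 5:2 and EtOAc at rt to about half conversion. In this acidic medium ring C does not open.
 - The (2R)-ketone should be reduced to the cis-(2R,4R)-flavan-4-ol bis-ether F4, which is removed by chromatography. The untouched (2S)-ketone is 10, so step 7 is bypassed.

- **Step 5.** Ring closure is an equilibrium and may stop short of completion, and long warming may start the allyl shift prematurely.
 - Fallback: the O1–C2 bond is made by substitution instead of conjugate addition.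
 - It sets out from 4, whose dianion (LDA, THF, −78 °C) is added to 6 to give the racemic aldol 3-hydroxy-1-[2-hydroxy-4-(2-methylbut-3-en-2-yloxy)phenyl]-3-[4-(2-methylbut-3-yn-2-yloxy)phenyl]propan-1-one F5.
 - An intramolecular Mitsunobu etherification (PPh3, DIAD, THF, 0 °C) then closes ring C and comes back to the route at 8.

**Further compounds**

F1 | step 8 | (E)-1-[2,4-dihydroxy-3-(3-methylbut-2-en-1-yl)phenyl]-3-(2,2-dimethyl-2H-chromen-6-yl)prop-2-en-1-one | CC(C)=CCc1c(O)ccc(C(=O)/C=C/c2ccc3c(c2)C=CC(C)(C)O3)c1O
F2 | step 8 | rac-2-(2,2-dimethyl-2H-chromen-6-yl)-7-hydroxy-8-(3-methylbut-2-en-1-yl)chroman-4-one | CC(C)=CCc1c(O)ccc2c1OC(c1ccc3c(c1)C=CC(C)(C)O3)CC2=O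
F3 | step 8 | (2R,4R)-2-(2,2-dimethyl-2H-chromen-6-yl)-8-(3-methylbut-2-en-1-yl)chromane-4,7-diol | CC(C)=CCc1c(O)ccc2c1O[C@@H](c1ccc3c(c1)C=CC(C)(C)O3)C[C@H]2O
F4 | step 6 | (2R,4R)-7-(2-methylbut-3-en-2-yloxy)-2-[4-(2-methylbut-3-yn-2-yloxy)phenyl]chroman-4-ol | C=CC(C)(C)Oc1ccc2c(c1)O[C@@H](c1ccc(OC(C)(C)C#C)cc1)C[C@H]2O
F5 | step 5 | rac-3-hydroxy-1-[2-hydroxy-4-(2-methylbut-3-en-2-yloxy)phenyl]-3-[4-(2-methylbut-3-yn-2-yloxy)phenyl]propan-1-one | C=CC(C)(C)Oc1ccc(C(=O)CC(O)c2ccc(OC(C)(C)C#C)cc2)c(O)c1
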